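The numbers were drawn at random within sensible limits; what happens was integrated by code.

substrate 0.010 M; reagent 0.0250 M; capture agent 3.00 mM; free catalyst 56 µM

    substrate + free catalyst → catalyst intermediate A (k1 = 525 M⁻¹ s⁻¹)
    reagent + catalyst intermediate A ⇌ catalyst intermediate B (K2 = 660 M⁻¹, k2 = 723 M⁻¹ s⁻¹)
    catalyst intermediate B → free catalyst + product (k3 = 1520 s⁻¹)
    catalyst intermediate B + capture agent → trapped intermediate (k4 = 1920 M⁻¹ s⁻¹)
    catalyst intermediate B → spent catalyst (k5 = 0.0273 s⁻¹)

- apparent order in reagent when 50% of the substrate are converted (percent change of the rate of making product for one percent more reagent charged)

- The easy step comes first: catalyst intermediate B gives product and free catalyst within 0.658 ms, and it goes back to catalyst intermediate A at a rate of just 1.10 s⁻¹, so I count each catalyst as passing through the round in one direction.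
- In the first instants, at the charged amounts, free catalyst waits 0.190 s for substrate and catalyst intermediate A waits 0.0553 s for reagent, a shorter wait. By my reckoning, 77.2% of the catalyst in the round therefore sits as free catalyst, the resting state.
- In the middle, at 50% conversion, c(substrate) is 5.00 mM and c(reagent) is 20.0 mM; each product takes one of each. The wait for substrate is now 0.381 s and the wait for reagent 0.0692 s.
- With the step from catalyst intermediate B, these waits add up to 0.451 s. This sum, the time one catalyst needs for one round at the amounts present, is the turn time that I carry: the rate of making product is the catalyst in the round divided by it.
- The reagent's part of the turn time is 15.3%, and one percent more reagent charged raises c(reagent) at that conversion by 1.25 percent. Each product costs a chance of trapping of 0.379%, a ratio with no reagent in it, so I take the catalyst in the round as unchanged at equal conversion. My order is 0.192.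
- Towards the end, substrate is the limiting reagent, so the wait for it keeps growing while trapped intermediate builds up with the product.
- The forecast, which takes “the cycle is two steps in series”, gives 0.192.
- The simulation gives 0.19, with 50% conversion reached at 36.3 s.
- At that moment the flask makes product at 8.21 × 10⁻⁵ M s⁻¹, and this rate times the turn time gives 37.0 µM of catalyst still in the round, 66.1% of the charge. The loss of catalyst intermediate B to trapped intermediate holds the rate down: the charge over that working catalyst is 1.51, and the run with this step taken away makes product, at that same conversion, at 1.51 times the actual rate.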